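**Plan**

- Ring locants: C1′ carries the coumarin, C2′ is the alkene CH, C3′ and C6′ are the ketones, C4′ is the carbinol carbon, C5′ is the CH2. The two ketones sit 1,4 to each other across the C1′=C2′ alkene, which is the pattern O2 leaves when it adds to the ends of a C3′=C2′–C1′=C6′ diene.
- Cuts: both carbonyl C–O bonds (C3′–O, C6′–O) go back through a peroxide bridge to that diene; the prenyl alkene goes back to allyl (cross-metathesis); the C1′–C3(coumarin) bond is a Stille bond; the C4′–CH2 bond comes from an allyl Grignard addition.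
- Forward: the carbocycle is bought as benzoquinone monoketal. Allyl is joined at C4′, the dienone is desymmetrised, and its dienyl triflate is coupled with a 3-stannylcoumarin. A temporary 1,2-dioxine ring is then closed with singlet oxygen and opened to the enedione; metathesis and desilylation finish the route.
- Stereochemistry: the only stereocentre, C4′ (R in the target), is set by ligand-controlled CuH reduction of one of two enantiotopic enone arms of an achiral dienone. No later step breaks a bond at C4′; the two peroxide bridgeheads are transient.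

Key step: step 8

Assumption: the sense of induction of the copper hydride catalyst is assigned by analogy; if the (R,R)-ligand should give the (R)-enone, the (S,S)-ligand is used and nothing else changes.

**Route**

Step 1
Reactants: 1 4,4-dimethoxycyclohexa-2,5-dien-1-one; 2 allylmagnesium bromide
Product: 4 4-allyl-4-hydroxycyclohexa-2,5-dien-1-one, via ketal carbinol 3 (not isolated)
Conditions: allylMgBr, THF, −78 °C; then 10% aq. AcOH, acetone, 0 °C to rt
Reagents that add atoms: water, O
Why: Grignard 1,2-addition to the free carbonyl of the quinone monoketal, then hydrolysis of the doubly allylic dimethyl ketal by dilute acetic acid, should give the achiral p-quinol, whose carbinol carbon carries two identical enone arms and is not yet a stereocentre.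

Step 2
Reactants: 4 4-allyl-4-hydroxycyclohexa-2,5-dien-1-one
Product: 5 4-allyl-4-(triethylsilyloxy)cyclohexa-2,5-dien-1-one
Conditions: Et3SiOTf, 2,6-lutidine, CH2Cl2, −78 to 0 °C
Reagents that add atoms: triethylsilyl trifluoromethanesulfonate, CC[Si](CC)(CC)OS(=O)(=O)C(F)(F)F
Why: Silylation of a hindered tertiary carbinol with a silyl triflate and a hindered pyridine base is standard, and the triethylsilyl ether shields the hydroxyl through the hydride, enolate, palladium and oxidation steps yet can be removed later with buffered fluoride.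

Step 3
Reactants: 5 4-allyl-4-(triethylsilyloxy)cyclohexa-2,5-dien-1-one
Product: 7 (S)-4-allyl-4-(triethylsilyloxy)cyclohex-2-en-1-one, via silyl dienol ether 6 (not isolated)
Conditions: Cu(OAc)2 (3 mol%), (R,R)-Ph-BPE (3.3 mol%), (EtO)2MeSiH, toluene, −20 °C; then K2CO3 (cat.), MeOH, 0 °C
Reagents that add atoms: none
Why: Enantioselective copper hydride conjugate reduction (desymmetrisation of a 4,4-disubstituted cyclohexa-2,5-dienone) should deliver hydride to the β-carbon of only one enantiotopic enone arm under control of the chiral bisphosphine, setting C4 as S (the future C4′), while the first-formed silyl dienol ether is no longer an enone and the isolated allyl alkene is inert to CuH.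

Step 4
Reactants: 7 (S)-4-allyl-4-(triethylsilyloxy)cyclohex-2-en-1-one
Product: 9 (R)-4-allyl-4-(triethylsilyloxy)cyclohexa-1,5-dien-1-yl trifluoromethanesulfonate, via lithium dienolate 8 (not isolated)
Conditions: LiN(SiMe3)2, THF, −78 °C; then PhNTf2, −78 to 0 °C
Reagents that add atoms: N-phenylbis(trifluoromethanesulfonimide), O=S(=O)(N(c1ccccc1)S(=O)(=O)C(F)(F)F)C(F)(F)F
Why: Kinetic α′-deprotonation of the cyclohex-2-enone (C6 is the only acidic position because C4 is quaternary) gives the cross-conjugated lithium dienolate, and its O-triflation is the standard entry to 2-triflyloxy-1,3-dienes; the stereocentre is not involved.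

Step 5
Reactants: 10 7-methoxycoumarin
Product: 12 3-bromo-7-methoxycoumarin, via trans-dibromide 11 (not isolated)
Conditions: Br2 (1.05 equiv), CHCl3, 0 °C to rt; then Et3N, 0 °C to rt
Reagents that add atoms: bromine, BrBr
Why: Bromine addition across the coumarin C3=C4 bond followed by amine-induced loss of HBr (addition–elimination, the acidic C3–H leaving with the benzylic C4 bromide) should place bromine at C3, the α-carbon of the lactone.

Step 6
Reactants: 12 3-bromo-7-methoxycoumarin
Product: 13 7-methoxy-3-(tributylstannyl)coumarin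
Conditions: (Bu3Sn)2, Pd(PPh3)4 (5 mol%), toluene, 100 °C
Reagents that add atoms: hexabutylditin, CCCC[Sn](CCCC)(CCCC)[Sn](CCCC)(CCCC)CCCC
Why: Palladium-catalysed stannylation of a vinylic bromide with a distannane (oxidative addition, Sn–Sn transmetalation, reductive elimination) should give the Stille partner under neutral conditions that spare the lactone.

Step 7
Reactants: 9 (R)-4-allyl-4-(triethylsilyloxy)cyclohexa-1,5-dien-1-yl trifluoromethanesulfonate; 13 7-methoxy-3-(tributylstannyl)coumarin
Product: 14 3-[(4R)-4-allyl-4-(triethylsilyloxy)cyclohexa-1,5-dien-1-yl]-7-methoxy-2H-chromen-2-one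
Conditions: Pd(PPh3)4 (5 mol%), CuI (10 mol%), LiCl (3 equiv), DMF, 45 °C
Reagents that add atoms: none
Why: Stille cross-coupling, in which zerovalent palladium inserts into the dienyl C–OTf bond, chloride and CuI assist transmetalation of the α-stannyl lactone and reductive elimination forms the C1′–C3 bond, runs under neutral conditions that should leave the tertiary allylic silyl ether, the allyl group and C4′ untouched.

Step 8
Reactants: 14 3-[(4R)-4-allyl-4-(triethylsilyloxy)cyclohexa-1,5-dien-1-yl]-7-methoxy-2H-chromen-2-one
Product: 15 3-[(1R,4R,7R)-7-allyl-7-(triethylsilyloxy)-2,3-dioxabicyclo[2.2.2]oct-5-en-5-yl]-7-methoxy-2H-chromen-2-one (peroxide bridge anti to the silyloxy group)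
Conditions: O2, tetraphenylporphyrin (1 mol%), hν (>500 nm), CH2Cl2 over solid NaHCO3, −30 °C
Reagents that add atoms: oxygen, O=O
Why: Energy transfer from the photoexcited porphyrin converts dissolved O2 into singlet oxygen, which adds in a concerted suprafacial [4+2] fashion to C3′ and C6′ of the ring-locked s-cis diene and moves the alkene to C1′=C2′. The closest known reaction type is the sensitised photooxygenation of cyclohexa-1,3-dienes to 2,3-dioxabicyclo[2.2.2]oct-5-enes. The single ring that closes, the six-membered 1,2-dioxine bridge, is formed by the cycloaddition itself, both C–O bonds arising in one step. The two bridgehead stereocentres are necessarily cis to each other and their face is governed by the C4′ stereocentre, oxygen being expected to approach anti to the triethylsilyloxy group, although the facial outcome is immaterial because both bridgeheads become carbonyl carbons. The step needs chemoselectivity for the diene over the allyl alkene and the coumarin, which the substrate secures because a monosubstituted alkene is inert to the ene reaction, the coumarin C3=C4 bond is electron-poor and light above 500 nm excites only the sensitiser. Periselectivity for [4+2] over the ene reaction at the C5′ methylene rests on the cisoid ring diene, and exclusion of acid keeps the tertiary allylic silyl ether from ionising and aromatising the ring.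

Step 9
Reactants: 15 3-[(1R,4R,7R)-7-allyl-7-(triethylsilyloxy)-2,3-dioxabicyclo[2.2.2]oct-5-en-5-yl]-7-methoxy-2H-chromen-2-one
Product: 16 3-[(3R,4R)-4-allyl-3-hydroxy-6-oxo-4-(triethylsilyloxy)cyclohex-1-en-1-yl]-7-methoxy-2H-chromen-2-one
Conditions: Et3N (0.2 equiv), CH2Cl2, 0 °C
Reagents that add atoms: none
Why: Kornblum–DeLaMare rearrangement, in which the amine removes the less hindered C6′ bridgehead hydrogen as the O–O bond breaks, should give the C6′ ketone and the C3′ carbinol with its configuration retained from 15; removal of the other bridgehead hydrogen would give the regioisomeric hydroxy enone, which converges in step 10.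

Step 10
Reactants: 16 3-[(3R,4R)-4-allyl-3-hydroxy-6-oxo-4-(triethylsilyloxy)cyclohex-1-en-1-yl]-7-methoxy-2H-chromen-2-one
Product: 17 3-[(4R)-4-allyl-3,6-dioxo-4-(triethylsilyloxy)cyclohex-1-en-1-yl]-7-methoxy-2H-chromen-2-one
Conditions: Dess–Martin periodinane, pyridine, CH2Cl2, 0 °C to rt
Reagents that add atoms: none
Why: Dess–Martin oxidation of the secondary allylic alcohol under pyridine buffering is neutral enough for the β-silyloxy ketone and should give the 2-ene-1,4-dione, erasing the transient C3′ stereocentre and leaving C4′ untouched.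

Step 11
Reactants: 17 3-[(4R)-4-allyl-3,6-dioxo-4-(triethylsilyloxy)cyclohex-1-en-1-yl]-7-methoxy-2H-chromen-2-one; 18 2-methyl-2-butene
Product: 19 7-methoxy-3-[(4R)-4-(3-methylbut-2-en-1-yl)-3,6-dioxo-4-(triethylsilyloxy)cyclohex-1-en-1-yl]-2H-chromen-2-one
Conditions: second-generation Grubbs catalyst, (H2IMes)(PCy3)Cl2Ru=CHPh (5 mol%), 2-methyl-2-butene/CH2Cl2, 40 °C
Reagents that add atoms: none
Why: Olefin cross-metathesis of a monosubstituted alkene with excess 2-methyl-2-butene is the standard allyl-to-prenyl conversion, the ruthenium carbene engaging only the terminal alkene while the trisubstituted, electron-poor C1′=C2′ bond and the coumarin stay inert.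

Step 12
Reactants: 19 7-methoxy-3-[(4R)-4-(3-methylbut-2-en-1-yl)-3,6-dioxo-4-(triethylsilyloxy)cyclohex-1-en-1-yl]-2H-chromen-2-one
Product: 20 3-[(4R)-4-hydroxy-4-(3-methylbut-2-en-1-yl)-3,6-dioxocyclohex-1-en-1-yl]-7-methoxy-2H-chromen-2-one (CNP0250763.1)
Conditions: HF·pyridine, pyridine, THF, 0 °C
Reagents that add atoms: none
Why: Fluoride cleavage of the tertiary triethylsilyl ether with pyridine-buffered HF·pyridine should free the C4′ carbinol without dehydrating the β-hydroxy ketone, and since no bond to the stereocentre is broken the (R) configuration set in step 3 is delivered.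

**Compound list**

1 | 4,4-dimethoxycyclohexa-2,5-dien-1-one | COC1(OC)C=CC(=O)C=C1 | starting material
2 | allylmagnesium bromide | C=CC[Mg]Br | starting material
3 | 1-allyl-4,4-dimethoxycyclohexa-2,5-dien-1-ol | C=CCC1(O)C=CC(OC)(OC)C=C1 | intermediate
4 | 4-allyl-4-hydroxycyclohexa-2,5-dien-1-one | C=CCC1(O)C=CC(=O)C=C1 | intermediate
5 | 4-allyl-4-(triethylsilyloxy)cyclohexa-2,5-dien-1-one | C=CCC1(O[Si](CC)(CC)CC)C=CC(=O)C=C1 | intermediate
6 | (R)-{[4-allyl-4-(triethylsilyloxy)cyclohexa-1,5-dien-1-yl]oxy}diethoxy(methyl)silane | CCO[Si](C)(OCC)OC1=CC[C@](O[Si](CC)(CC)CC)(CC=C)C=C1 | intermediate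
7 | (S)-4-allyl-4-(triethylsilyloxy)cyclohex-2-en-1-one | O=C1C=C[C@@](O[Si](CC)(CC)CC)(CC=C)CC1 | intermediate
8 | lithium (R)-4-allyl-4-(triethylsilyloxy)cyclohexa-1,5-dien-1-olate | [Li+].[O-]C1=CC[C@](O[Si](CC)(CC)CC)(CC=C)C=C1 | intermediate
9 | (R)-4-allyl-4-(triethylsilyloxy)cyclohexa-1,5-dien-1-yl trifluoromethanesulfonate | O=S(=O)(OC1=CC[C@](O[Si](CC)(CC)CC)(CC=C)C=C1)C(F)(F)F | intermediate
10 | 7-methoxycoumarin | COc1ccc2ccc(=O)oc2c1 | starting material
11 | trans-3,4-dibromo-7-methoxychroman-2-one (racemic, one enantiomer drawn) | COc1ccc2[C@@H](Br)[C@H](Br)C(=O)Oc2c1 | intermediate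
12 | 3-bromo-7-methoxycoumarin | COc1ccc2cc(Br)c(=O)oc2c1 | intermediate
13 | 7-methoxy-3-(tributylstannyl)coumarin | CCCC[Sn](CCCC)(CCCC)c1cc2ccc(OC)cc2oc1=O | intermediate
14 | 3-[(4R)-4-allyl-4-(triethylsilyloxy)cyclohexa-1,5-dien-1-yl]-7-methoxy-2H-chromen-2-one | C1=C[C@@](O[Si](CC)(CC)CC)(CC=C)CC=C1c1cc2ccc(OC)cc2oc1=O | intermediate
15 | 3-[(1R,4R,7R)-7-allyl-7-(triethylsilyloxy)-2,3-dioxabicyclo[2.2.2]oct-5-en-5-yl]-7-methoxy-2H-chromen-2-one | C=CC[C@@]1(O[Si](CC)(CC)CC)C[C@H]2OO[C@@H]1C=C2c3cc4ccc(OC)cc4oc3=O | intermediate
16 | 3-[(3R,4R)-4-allyl-3-hydroxy-6-oxo-4-(triethylsilyloxy)cyclohex-1-en-1-yl]-7-methoxy-2H-chromen-2-one | C=CC[C@@]1(O[Si](CC)(CC)CC)CC(=O)C(c2cc3ccc(OC)cc3oc2=O)=C[C@H]1O | intermediate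
17 | 3-[(4R)-4-allyl-3,6-dioxo-4-(triethylsilyloxy)cyclohex-1-en-1-yl]-7-methoxy-2H-chromen-2-one | C=CC[C@@]1(O[Si](CC)(CC)CC)CC(=O)C(c2cc3ccc(OC)cc3oc2=O)=CC1=O | intermediate
18 | 2-methyl-2-butene | CC=C(C)C | starting material
19 | 7-methoxy-3-[(4R)-4-(3-methylbut-2-en-1-yl)-3,6-dioxo-4-(triethylsilyloxy)cyclohex-1-en-1-yl]-2H-chromen-2-one | CC(C)=CC[C@@]1(O[Si](CC)(CC)CC)CC(=O)C(c2cc3ccc(OC)cc3oc2=O)=CC1=O | intermediate
20 | 3-[(4R)-4-hydroxy-4-(3-methylbut-2-en-1-yl)-3,6-dioxocyclohex-1-en-1-yl]-7-methoxy-2H-chromen-2-one | COc1ccc2cc(C3=CC(=O)[C@@](O)(CC=C(C)C)CC3=O)c(=O)oc2c1 | target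

**Summary**

Total step count: 12. Longest linear sequence: 10 steps (steps 1–4 and 7–12); the coumarin branch (steps 5 and 6) joins at step 7.

Steps most likely to fail:

1. Step 3. The catalyst may discriminate poorly between the two enantiotopic enone arms, since the only handle is the difference between a silyloxy and an allyl group at the remote quaternary carbon, and 1,2-reduction of the carbonyl may compete. Fallback, setting out from 5: both enone alkenes are reduced with [(Ph3P)CuH]6 (the allyl group is untouched) to the achiral ketone 4-allyl-4-(triethylsilyloxy)cyclohexan-1-one F1. A C2-symmetric chiral lithium amide, LiN[(R)-CH(Me)Ph]2 (or its enantiomer, as required), with Me3SiCl present at −100 °C, then removes one of the two enantiotopic α-hydrogens and gives the silyl enol ether (S)-{[4-allyl-4-(triethylsilyloxy)cyclohex-1-en-1-yl]oxy}trimethylsilane F2. Saegusa–Ito dehydrogenation with Pd(OAc)2 in MeCN brings the route back at enone 7.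

2. Step 8. The coumarinyl group at C1′ makes the diene electron-poor, so cycloaddition may be slow enough for the ene reaction at the C5′ methylene, light-driven reactions of the coumarin chromophore or loss of silanol with aromatisation to take over. Fallback, setting out from 14 and returning at 15: the same peroxide is formed in the dark with ground-state oxygen through the diene radical cation, using catalytic tris(4-bromophenyl)aminium hexachloroantimonate, (4-BrC6H4)3N·SbCl6, O2 and 2,6-di-tert-butylpyridine in CH2Cl2 at −78 °C. This is a chain cation-radical oxygenation known for conjugated dienes, forms the same two C–O bonds and makes no new compound.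

3. Step 12. As the silyl group leaves, the freed β-hydroxy ketone may lose water across C4′–C5′ (giving a benzoquinone and destroying the stereocentre) or undergo an α-ketol shift. Fallback, setting out from 15 and returning at 20: the silyl group is removed before either ketone exists and the last step becomes a neutral oxidation.
   - Thiourea in MeOH reduces the peroxide to the cis-enediol 3-[(3R,4R,6R)-4-allyl-3,6-dihydroxy-4-(triethylsilyloxy)cyclohex-1-en-1-yl]-7-methoxy-2H-chromen-2-one F3.
   - Bu4NF in THF cleaves the silyl ether at this carbonyl-free stage to the triol 3-[(3R,4R,6R)-4-allyl-3,4,6-trihydroxycyclohex-1-en-1-yl]-7-methoxy-2H-chromen-2-one F4.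
   - Cross-metathesis with 18 and the second-generation Grubbs catalyst gives the prenyl triol 7-methoxy-3-[(3R,4R,6R)-3,4,6-trihydroxy-4-(3-methylbut-2-en-1-yl)cyclohex-1-en-1-yl]-2H-chromen-2-one F5.
   - Dess–Martin periodinane with pyridine oxidises both secondary allylic alcohols, leaves the tertiary carbinol and gives 20 directly.

Further compounds
F1 | step 3 | 4-allyl-4-(triethylsilyloxy)cyclohexan-1-one | C=CCC1(O[Si](CC)(CC)CC)CCC(=O)CC1
F2 | step 3 | (S)-{[4-allyl-4-(triethylsilyloxy)cyclohex-1-en-1-yl]oxy}trimethylsilane | C[Si](C)(C)OC1=CC[C@@](O[Si](CC)(CC)CC)(CC=C)CC1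
F0 | step 8 | none | none
F3 | step 12 | 3-[(3R,4R,6R)-4-allyl-3,6-dihydroxy-4-(triethylsilyloxy)cyclohex-1-en-1-yl]-7-methoxy-2H-chromen-2-one | C=CC[C@@]1(O[Si](CC)(CC)CC)C[C@@H](O)C(c2cc3ccc(OC)cc3oc2=O)=C[C@H]1O
F4 | step 12 | 3-[(3R,4R,6R)-4-allyl-3,4,6-trihydroxycyclohex-1-en-1-yl]-7-methoxy-2H-chromen-2-one | C=CC[C@@]1(O)C[C@@H](O)C(c2cc3ccc(OC)cc3oc2=O)=C[C@H]1O
F5 | step 12 | 7-methoxy-3-[(3R,4R,6R)-3,4,6-trihydroxy-4-(3-methylbut-2-en-1-yl)cyclohex-1-en-1-yl]-2H-chromen-2-one | CC(C)=CC[C@@]1(O)C[C@@H](O)C(c2cc3ccc(OC)cc3oc2=O)=C[C@H]1O
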